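## Structural features

- The target is a trans-fused hydroazulene diester. A cyclopentane (C4–C5–C6–C7–C8) shares the C4–C8 bond with a cycloheptene (C1=C2–C3–C4–C8–C9–C10) whose only alkene is the trisubstituted C1=C2 bond, with a methyl on C1.
- Five stereocentres form one unbroken array: C3–C4–C8–C9 along the seven-membered ring, with C7 attached to C8. C4 is quaternary (angular methyl), C7 is a tertiary carbinol carrying isopropyl, and C8 is the ring-fusion methine trans to the angular methyl.
- O3 and O7 lie on the face opposite the angular methyl; O9 lies on the methyl face.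
- The three oxygens carry three different things: hydrogen on O7, an isovaleryl group on allylic O3, and a 4-hydroxybenzoyl group with a free phenol on O9.
- Fragile points are the allylic ester (ionisation), the phenolic benzoate (base, acyl transfer) and the tertiary alcohol β to C9. At the C9 ketone stage this last feature invites β-elimination, and the β,γ-alkene can slip into conjugation.
- The real difficulty is the congested C4/C8/C7 triad: a quaternary carbon beside a methine that must carry C9 trans to a fully substituted carbinol. The second difficulty is closing the seven-membered ring next to that quaternary carbon without losing the alkene geometry.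
- The key step uses the fact that C3 is both allylic to the ring alkene and attached to quaternary C4. An alkenyl metal at C2 adding to a non-enolisable aldehyde at C3 creates the C2–C3 bond, the carbinol and the seven-membered ring together.

## Logic of the disconnections

**36 from 35.** The O7–Si and aryl O–Si bonds are cut, so the last step is a deprotection that touches neither ester. This hides the two acidic hydroxyls during both acylations. The demand is that a hindered tertiary silyl ether must come off under mild conditions, which is why O7 carries triethylsilyl and not a bulkier group.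

**35 from 30 and 33 (33 from 31).** The C9–O acyl bond is cut. The aroyl group is the more base-sensitive ester, so it enters last, with its phenol masked. The forward step must acylate a hindered secondary alcohol lying cis to the angular methyl.

**30 from 29, and 29 from 28.** The C9–H bond is cut, then the C9 carbonyl is traced to a thioketal. C9 can then travel through the synthesis as an acyl-anion equivalent, and its stereocentre is set late on a rigid bicycle. The demands are hydride delivery from the face away from the angular methyl and a neutral unmasking that spares a β,γ-unsaturated, β-silyloxy ketone.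

**28 from 27.** The C3–O acyl bond is cut. Acylating first leaves C9 as the only free hydroxyl later on. The forward step needs only a hindered allylic alcohol to accept an aliphatic acyl group.

**27 from 25 (through 26).** The C2–C3 bond is cut, opening the seven-membered ring to a cyclopentane that holds an aldehyde on C4 and a Z-iodoalkene chain on C9. This one cut removes a ring, a stereocentre and the alkene placement problem. The forward step needs an alkenyl metal that keeps its geometry, ignores the thioketal and silyl ether, and adds to a neopentyl aldehyde.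

**25 from 24, and 24 from 23.** These are adjustments at C3 only (aldehyde from alcohol from silyl ether). O3 is kept as a primary triethylsilyl ether through the carbanion chemistry so that the carbanion is not quenched and silicon cannot wander from tertiary O7 to primary O3. The demand is selective removal of the primary silyl ether beside the tertiary one.

**23 from 12, 19 and 16 (19 from 17; 16 from 15 from 13).** The C8–C9 and C9–C10 bonds are cut in a single operation, with C9 as a silylated dithiane linchpin. Three fragments of low complexity result, and the O7 silyl group arrives by migration. The demand is an SN2 opening at C8, next to the quaternary carbon, anti to the epoxide oxygen.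

**12 from 11, 11 from 10, 10 from 9.** The epoxide C–O bonds are cut. The C3 hydroxyl is used once, free, to place oxygen on its own face of the alkene, which fixes O7 cis to C3. The cost is one protecting-group exchange at O3.

**9 from 7 (through 8).** The C4–C8 bond and the C7=C8 alkene are cut. The quaternary centre becomes a tertiary C–H stereocentre in an open-chain ketone. The forward insertion must go with retention and must find only one C–H bond five atoms from the carbene.

**7 from 2 and 4 (2 from 1; 4 from 3).** The C5–C6 bond is cut, giving a chiral four-carbon bromide and a methyl ketone. The demand is regioselective alkylation at the methyl group, met by the hydrazone.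

## Other disconnections considered

**Alternative 1:** The cut is C4–C8 in the five-membered ring. Rh2(OAc)4 would decompose diazo keto ester A2, and the carbenoid at C8 would insert into the tertiary C4–H bond with retention to give cyclopentanone A1 (C7 as ketone, C9 as an ester on C8).
- *In favour.* It is catalytic. It uses the same stereocentre and the same retention logic as step 4, so it is the equal of the chosen plan for setting C4. Mechanistically the two insertions are close relatives. C8 leaves the step already bonded to C9, so no nucleophile ever has to attack C8 beside the quaternary carbon. On that point it is better than step 11 of the chosen plan.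
- *Against.* The C7 carbonyl sits in a β-keto ester whose C8–H is acidic, so an isopropyl nucleophile would deprotonate before adding. The O7 configuration would then depend on reagent approach to a cyclopentanone, not on a hydroxyl-directed, stereospecific epoxide sequence. The C9 ester must still be turned into a ketone carrying the iodoalkene arm. The seven-membered ring is not addressed at all.
- *Step economy.* The cyclopentane arrives in about as many steps, but the corrections at C7 and C9 should cost more than the three-component coupling of step 11 saves.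

**Alternative 2:** The cut is the C7–O bond. I2 would activate the C6=C7 alkene of acid A4, and the carboxylate on C4 would open the iodonium ion at tertiary C7 from its own face to give bridged iodolactone A3.
- *In favour.* The bridge enforces the cis relation of O7 and C3 geometrically. That is at least the equal of the directed epoxidation of step 6 and arguably more certain. The lactone masks O7 and C3 in one group, so no hindered silyl ether would have to be removed at the end, which is better than step 20. Anti addition with Markovnikov opening is stereospecific.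
- *Against.* A4 already needs C8 with its C9 chain trans to the carboxyl group, so the hardest bond is left unsolved. The step makes a ring and a C–I bond that the target lacks: iodine must be removed by radical reduction beside an alkenyl bromide, and the strained lactone must be brought down to the aldehyde level, where it would rest as a lactol, a poorer electrophile for the chromium step than free aldehyde 25. The alkenyl bromide is also less reactive than an iodide in nickel/chromium chemistry.
- *Step economy.* The extra redox and dehalogenation steps roughly cancel the two silyl operations saved, so there is no net gain.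

**Alternative 3:** The cuts are C1–C10 and C3–C4, the whole seven-membered ring. A chiral dirhodium tetracarboxylate such as Rh2(S-DOSP)4 would decompose vinyldiazoacetate A6. The carbenoid would cyclopropanate the enol ether alkene (C9=C10) of diene A7, and the cis-divinylcyclopropane would rearrange to cycloheptadiene A5.
- *In favour.* It is the most convergent idea. Two bonds, the ring and the C3/C4 stereocentres come from two achiral fragments in one catalytic asymmetric, stereospecific operation. O3 and O9 are already in place. For building the seven-membered ring it is better in step economy than steps 8–14 of the chosen plan.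
- *Against.* A5 carries an ester on C1 where the target has methyl. C7 has neither oxygen nor isopropyl, and C8 is sp2. The tertiary carbinol and the trans ring fusion, the most crowded part of the molecule, would have to be built on the finished bicycle without a directing group. The rearrangement must form quaternary C4 from a fully substituted alkene terminus, which is the slow case and could stall at the cyclopropanation stage. Absolute control would rest on the catalyst, not on a purchased stereocentre.
- *Step economy.* The front end is shorter and the back end longer. Overall it is not shorter and is riskier at C7/C8.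

Key step: step 14

**Remarks before the steps**

- Atom numbers used throughout: seven-membered ring C1(Me)=C2–C3–C4(Me)–C8(H)–C9–C10; five-membered ring C4–C5–C6–C7(O, i-Pr)–C8. CIP descriptors in descriptive names use these numbers.
- Structure check: 25 and 27 carry the target configuration at C4, C7 and C8 (and C3 in 27) and the Z-iodoalkene that a cis ring alkene needs, so no atom or descriptor had to be corrected. The design changes concern spectator groups only: triethylsilyl on O7, a temporary triethylsilyl ether on O3 during step 11, and the dithiane kept through the ring closure.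
- Assumption: (R)-3-bromo-2-methylpropan-1-ol is taken as the commercial source of C3–C5. It carries the same stereocentre as methyl (R)-3-hydroxy-2-methylpropanoate with the ester carbon already at the CH2Br level, which saves a reduction and a halogenation.

## Route

Step 1
Reactants: 1 (R)-3-bromo-2-methylpropan-1-ol
Product: 2 (R)-(3-bromo-2-methylpropoxy)(tert-butyl)diphenylsilane
Conditions: t-BuPh2SiCl, imidazole, CH2Cl2, 0 °C to rt
Reagents that add atoms: tert-butyl(chloro)diphenylsilane, CC(C)(C)[Si](Cl)(c1ccccc1)c1ccccc1
Why: Imidazole-promoted silylation of a primary alcohol; the bulky silyl ether survives amide bases, organolithiums and the carbene step, and the stereocentre is not touched.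

Step 2
Reactants: 3 3-methylbutan-2-one
Product: 4 3-methylbutan-2-one N,N-dimethylhydrazone
Conditions: Me2NNH2, AcOH (cat.), EtOH, reflux
Reagents that add atoms: N,N-dimethylhydrazine, CN(C)N
Why: Condensation of a methyl ketone with a 1,1-disubstituted hydrazine; the hydrazone is the regiochemically reliable enolate equivalent for alkylation at the methyl carbon.

Step 3
Reactants: 4 3-methylbutan-2-one N,N-dimethylhydrazone; 2 (R)-(3-bromo-2-methylpropoxy)(tert-butyl)diphenylsilane
Product: 7 (S)-7-[(tert-butyldiphenylsilyl)oxy]-2,6-dimethylheptan-3-one, via lithium azaenolate 5 (not isolated), via alkylated hydrazone 6 (not isolated)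
Conditions: LiN(i-Pr)2, THF, 0 °C; then 2, THF/DMPU, –78 °C to rt; then aq. oxalic acid, Et2O, rt
Reagents that add atoms: water, O
Why: Metalated-hydrazone alkylation: the amide base deprotonates the less substituted α-carbon, the azaenolate displaces the primary bromide by SN2 to form C5–C6, and mild biphasic acid returns the ketone without harming the silyl ether. The stereocentre is β to the reacting carbon and cannot epimerise.

Step 4
Reactants: 7 (S)-7-[(tert-butyldiphenylsilyl)oxy]-2,6-dimethylheptan-3-one
Product: 9 (S)-tert-butyl[(3-isopropyl-1-methylcyclopent-2-en-1-yl)methoxy]diphenylsilane, via alkylidene carbene 8 (not isolated)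
Conditions: Me3SiCHN2, n-BuLi, THF, –78 °C; then 7, –78 °C to rt
Reagents that add atoms: (trimethylsilyl)diazomethane, C[Si](C)(C)C=[N+]=[N-]
Why: Lithiated (trimethylsilyl)diazomethane adds to the ketone, and Peterson-type loss of silanolate followed by loss of N2 gives carbene 8, which undergoes 1,5 C–H insertion into the only C–H bond five atoms away, the tertiary C4–H, forming C8–C4 and the cyclopentene. The insertion is concerted and goes with retention, so the stereocentre of 1 becomes quaternary C4 with the target configuration.

Step 5
Reactants: 9 (S)-tert-butyl[(3-isopropyl-1-methylcyclopent-2-en-1-yl)methoxy]diphenylsilane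
Product: 10 (S)-(3-isopropyl-1-methylcyclopent-2-en-1-yl)methanol
Conditions: Bu4NF, THF, rt
Reagents that add atoms: none
Why: Fluoride cleavage of the silyl ether frees the homoallylic hydroxyl that must direct the epoxidation.

Step 6
Reactants: 10 (S)-(3-isopropyl-1-methylcyclopent-2-en-1-yl)methanol
Product: 11 [(1S,2R,5S)-5-isopropyl-2-methyl-6-oxabicyclo[3.1.0]hexan-2-yl]methanol
Conditions: VO(acac)2 (cat.), t-BuOOH, CH2Cl2, 0 °C to rt
Reagents that add atoms: tert-butyl hydroperoxide, CC(C)(C)OO
Why: Hydroxyl-directed epoxidation of a homoallylic alcohol: the vanadium alkoxide–peroxide complex delivers oxygen to the alkene face that bears CH2OH, so the epoxide oxygen (later O7) is cis to C3 and trans to the angular methyl. The trisubstituted alkene is electron-rich enough for this reagent.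

Step 7
Reactants: 11 [(1S,2R,5S)-5-isopropyl-2-methyl-6-oxabicyclo[3.1.0]hexan-2-yl]methanol
Product: 12 triethyl{[(1S,2R,5S)-5-isopropyl-2-methyl-6-oxabicyclo[3.1.0]hexan-2-yl]methoxy}silane
Conditions: Et3SiCl, imidazole, CH2Cl2, 0 °C
Reagents that add atoms: chlorotriethylsilane, CC[Si](CC)(CC)Cl
Why: Silylation of the primary alcohol; O3 must be masked before the carbanion chemistry of step 11, and a primary triethylsilyl ether can later be removed beside the tertiary one.

Step 8
Reactants: 13 prop-2-yn-1-ol
Product: 15 (Z)-3-iodo-2-methylprop-2-en-1-ol, via alkenylmagnesium chelate 14 (not isolated)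
Conditions: MeMgBr, CuI (cat.), THF, –10 °C to rt; then I2, THF, –10 °C
Reagents that add atoms: methylmagnesium bromide, C[Mg]Br; iodine, II
Why: Copper-catalysed anti-carbomagnesiation of the propargylic alkoxide puts methyl on the internal carbon and magnesium on the terminal carbon cis to the CH2O group (chelate 14). Iodinolysis with retention gives the Z-iodoalkene, the geometry the ring needs.

Step 9
Reactants: 15 (Z)-3-iodo-2-methylprop-2-en-1-ol
Product: 16 (Z)-3-bromo-1-iodo-2-methylprop-1-ene
Conditions: CBr4, PPh3, CH2Cl2, 0 °C
Reagents that add atoms: tetrabromomethane, BrC(Br)(Br)Br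
Why: Appel bromination of a primary allylic alcohol under neutral conditions; alkene geometry and the C–I bond are unaffected.

Step 10
Reactants: 17 1,3-dithiane
Product: 19 2-(triethylsilyl)-1,3-dithiane, via 2-lithio-1,3-dithiane 18 (not isolated)
Conditions: n-BuLi, THF, –30 °C; then Et3SiCl, –78 °C to rt
Reagents that add atoms: chlorotriethylsilane, CC[Si](CC)(CC)Cl
Why: Deprotonation of the dithiane C2–H (Corey–Seebach umpolung) and C-silylation give the linchpin that becomes C9 and carries the future O7 silyl group.

Step 11
Reactants: 19 2-(triethylsilyl)-1,3-dithiane; 12 triethyl{[(1S,2R,5S)-5-isopropyl-2-methyl-6-oxabicyclo[3.1.0]hexan-2-yl]methoxy}silane; 16 (Z)-3-bromo-1-iodo-2-methylprop-1-ene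
Product: 23 2-[(1R,2S,5S)-2-isopropyl-5-methyl-2-(triethylsilyloxy)-5-(triethylsilyloxymethyl)cyclopentyl]-2-[(Z)-3-iodo-2-methylprop-2-en-1-yl]-1,3-dithiane, via lithiated silyl dithiane 20 (not isolated), via lithium alkoxide 21 (not isolated), via dithianyl lithium 22 (not isolated)
Conditions: 19, t-BuLi, Et2O, –78 to –45 °C; then 12, Et2O, –45 °C to rt; then 16, HMPA, Et2O, –78 to –20 °C
Reagents that add atoms: none
Why: Three-component anion relay coupling: 20 opens the epoxide by SN2 at C8, the only epoxide carbon bearing hydrogen, anti to oxygen (from the methyl face), which sets C8 with C9 trans to O7. HMPA then triggers the 1,4-Brook shift of silicon from C9 to the tertiary alkoxide, and the new carbanion 22 is alkylated by the allylic bromide to form C9–C10. Iodine–lithium exchange is not expected, since it would trade a sulfur-stabilised carbanion for a more basic alkenyllithium.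

Step 12
Reactants: 23 2-[(1R,2S,5S)-2-isopropyl-5-methyl-2-(triethylsilyloxy)-5-(triethylsilyloxymethyl)cyclopentyl]-2-[(Z)-3-iodo-2-methylprop-2-en-1-yl]-1,3-dithiane
Product: 24 [(1S,2R,3S)-2-{2-[(Z)-3-iodo-2-methylprop-2-en-1-yl]-1,3-dithian-2-yl}-3-isopropyl-1-methyl-3-(triethylsilyloxy)cyclopentyl]methanol
Conditions: PPTS (cat.), MeOH/CH2Cl2, 0 °C
Reagents that add atoms: none
Why: Acid-catalysed methanolysis distinguishes the unhindered primary silyl ether from the tertiary, isopropyl-flanked one, which solvolyses far more slowly; thioketal and iodoalkene are inert.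

Step 13
Reactants: 24 [(1S,2R,3S)-2-{2-[(Z)-3-iodo-2-methylprop-2-en-1-yl]-1,3-dithian-2-yl}-3-isopropyl-1-methyl-3-(triethylsilyloxy)cyclopentyl]methanol
Product: 25 (1S,2R,3S)-2-{2-[(Z)-3-iodo-2-methylprop-2-en-1-yl]-1,3-dithian-2-yl}-3-isopropyl-1-methyl-3-(triethylsilyloxy)cyclopentane-1-carbaldehyde
Conditions: SO3·pyridine, DMSO, i-Pr2NEt, CH2Cl2, 0 °C
Reagents that add atoms: none
Why: Parikh–Doering oxidation of the neopentyl primary alcohol, a method compatible with thioketals. The aldehyde has no α-hydrogen, so it cannot epimerise, and the O7 silyl ether keeps it from closing to a bridged lactol.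

Step 14
Reactants: 25 (1S,2R,3S)-2-{2-[(Z)-3-iodo-2-methylprop-2-en-1-yl]-1,3-dithian-2-yl}-3-isopropyl-1-methyl-3-(triethylsilyloxy)cyclopentane-1-carbaldehyde
Product: 27 (3R,4S,7S,8R)-hydroazulene allylic alcohol (C1=C2; C3–OH trans to the C4 methyl; C7–OSiEt3; C9 as 1,3-dithiane), via alkenylchromium dichloride 26 (not isolated)
Conditions: CrCl2 (excess), NiCl2 (cat.), degassed DMSO/THF, rt, high dilution
Reagents that add atoms: none
Why: CrCl2 reduces NiCl2 to zerovalent nickel, which inserts into the C2–I bond with retention of the Z geometry; transmetalation to trivalent chromium gives alkenylchromium 26, a weakly basic nucleophile that adds to the C3 aldehyde and is held as the chromium alkoxide, the strong Cr–O bond driving the addition. This is an intramolecular Nozaki–Hiyama–Kishi reaction, and the closest known type is the closure of medium rings from alkenyl iodides and aldehydes. The seven-membered ring closes in the 7-exo-trig mode (C2 attacks a carbonyl whose C=O bond lies outside the forming ring), helped by the cis C10/C2 geometry of the alkene and by the gem-disubstituent effect of the C9 dithiane and quaternary C4, which turn the chain toward the aldehyde. The new C3 stereocentre is under substrate control: in the chair-like closure the chromium-bound oxygen is expected to lie anti to the axial C4 methyl, away from the double gauche contact with that methyl and C5, which gives the 3R alcohol with O3 trans to the angular methyl. The step needs chemoselectivity for the aldehyde and freedom from enolisation; the aldehyde on quaternary C4 has no α-hydrogen, and organochromium reagents leave thioketals, silyl ethers and the trisubstituted alkene alone. High dilution suppresses intermolecular addition.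

Step 15
Reactants: 27 (3R,4S,7S,8R)-hydroazulene allylic alcohol
Product: 28 (3R,4S,7S,8R)-hydroazulene C3 3-methylbutanoate (C7–OSiEt3; C9 as 1,3-dithiane)
Conditions: 3-methylbutanoyl chloride, pyridine, DMAP (cat.), CH2Cl2, 0 °C to rt
Reagents that add atoms: 3-methylbutanoyl chloride, CC(C)CC(Cl)=O
Why: DMAP-catalysed acylation of the hindered secondary allylic alcohol with retention at C3; no other free hydroxyl is present.

Step 16
Reactants: 28 (3R,4S,7S,8R)-hydroazulene C3 3-methylbutanoate
Product: 29 (3R,4S,7S,8R)-hydroazulene C9 ketone (C3 3-methylbutanoate; C7–OSiEt3)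
Conditions: MeI, CaCO3, MeCN/H2O, 45 °C
Reagents that add atoms: water, O
Why: Alkylative hydrolysis of the thioketal: S-methylation makes sulfur a leaving group and water delivers the C9 carbonyl under carbonate buffering. These near-neutral conditions are chosen because the β,γ-unsaturated, β-silyloxy ketone is sensitive to acid and base; the crude ketone is reduced at once.

Step 17
Reactants: 29 (3R,4S,7S,8R)-hydroazulene C9 ketone
Product: 30 (3R,4S,7S,8S,9R)-hydroazulene C9 alcohol (C3 3-methylbutanoate; C7–OSiEt3; O9 cis to the C4 methyl)
Conditions: NaBH4, CeCl3·7H2O, MeOH, –78 to –40 °C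
Reagents that add atoms: none
Why: Luche-type 1,2-reduction, fast and weakly basic. Hydride should reach C9 from the face opposite the axial C4 methyl and the C7 isopropyl, which both lie over the other face, giving the 9R alcohol; the ester is not reduced at this temperature.

Step 18
Reactants: 31 4-hydroxybenzoic acid
Product: 33 4-(tert-butyldimethylsilyloxy)benzoic acid, via silyl ester 32 (not isolated)
Conditions: t-BuMe2SiCl, imidazole, DMF, rt; then AcOH/THF/H2O, rt
Reagents that add atoms: tert-butyl(chloro)dimethylsilane, CC(C)(C)[Si](C)(C)Cl
Why: Exhaustive silylation, then selective hydrolysis of the labile silyl ester under mild acid, which leaves the aryl silyl ether in place.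

Step 19
Reactants: 33 4-(tert-butyldimethylsilyloxy)benzoic acid; 30 (3R,4S,7S,8S,9R)-hydroazulene C9 alcohol
Product: 35 (3R,4S,7S,8S,9R)-bis-silyl ether of the target (O7–SiEt3; aryl O–Si-t-BuMe2), via mixed anhydride 34 (not isolated)
Conditions: 33, 2,4,6-trichlorobenzoyl chloride, Et3N, toluene, rt; then 30, DMAP, toluene, rt to 40 °C
Reagents that add atoms: none
Why: Yamaguchi esterification: DMAP attacks the mixed anhydride at the less hindered aroyl carbonyl and the acylpyridinium acylates the C9 alcohol with retention. O7 and the phenol are silylated, so only C9–OH can react.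

Step 20
Reactants: 35 (3R,4S,7S,8S,9R)-bis-silyl ether of the target
Product: 36 (3S,3aS,4R,8R,8aS)-3-hydroxy-3-isopropyl-6,8a-dimethyl-8-(3-methylbutanoyloxy)-1,2,3,3a,4,5,8,8a-octahydroazulen-4-yl 4-hydroxybenzoate
Conditions: HF·pyridine, pyridine, THF, 0 °C to rt
Reagents that add atoms: none
Why: Fluoride cleavage of both Si–O bonds under buffered, mildly acidic conditions that promote neither ester hydrolysis nor acyl migration. Triethylsilyl was chosen for O7 so that this hindered tertiary ether can be removed here.

## Compound list

1 | (R)-3-bromo-2-methylpropan-1-ol | OC[C@@H](C)CBr | starting material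
2 | (R)-(3-bromo-2-methylpropoxy)(tert-butyl)diphenylsilane | CC(C)(C)[Si](OC[C@@H](C)CBr)(c1ccccc1)c1ccccc1 | intermediate
3 | 3-methylbutan-2-one | CC(C)C(C)=O | starting material
4 | 3-methylbutan-2-one N,N-dimethylhydrazone (C=N geometry not defined) | CC(C)C(C)=NN(C)C | intermediate
5 | lithium azaenolate of 4, metalated at the methyl carbon | [Li]N(N(C)C)C(=C)C(C)C | intermediate (not isolated)
6 | (S)-7-[(tert-butyldiphenylsilyl)oxy]-2,6-dimethylheptan-3-one N,N-dimethylhydrazone | CC(C)C(CC[C@H](C)CO[Si](c1ccccc1)(c1ccccc1)C(C)(C)C)=NN(C)C | intermediate (not isolated)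
7 | (S)-7-[(tert-butyldiphenylsilyl)oxy]-2,6-dimethylheptan-3-one | CC(C)C(=O)CC[C@H](C)CO[Si](c1ccccc1)(c1ccccc1)C(C)(C)C | intermediate
8 | alkylidene carbene derived from 7 (C=O replaced by C=C:) | CC(C)C(=[C])CC[C@H](C)CO[Si](c1ccccc1)(c1ccccc1)C(C)(C)C | intermediate (not isolated)
9 | (S)-tert-butyl[(3-isopropyl-1-methylcyclopent-2-en-1-yl)methoxy]diphenylsilane | CC(C)C1=C[C@@](C)(CO[Si](c2ccccc2)(c2ccccc2)C(C)(C)C)CC1 | intermediate
10 | (S)-(3-isopropyl-1-methylcyclopent-2-en-1-yl)methanol | CC(C)C1=C[C@@](C)(CO)CC1 | intermediate
11 | [(1S,2R,5S)-5-isopropyl-2-methyl-6-oxabicyclo[3.1.0]hexan-2-yl]methanol (epoxide cis to CH2OH) | CC(C)[C@@]12CC[C@](C)(CO)[C@@H]1O2 | intermediate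
12 | triethyl{[(1S,2R,5S)-5-isopropyl-2-methyl-6-oxabicyclo[3.1.0]hexan-2-yl]methoxy}silane | CC(C)[C@@]12CC[C@](C)(CO[Si](CC)(CC)CC)[C@@H]1O2 | intermediate
13 | prop-2-yn-1-ol | C#CCO | starting material
14 | 4-methyl-2,5-dihydro-1,2-oxamagnesole (cyclic alkenylmagnesium alkoxide) | CC1=C[Mg]OC1 | intermediate (not isolated)
15 | (Z)-3-iodo-2-methylprop-2-en-1-ol | OC/C(C)=C\I | intermediate
16 | (Z)-3-bromo-1-iodo-2-methylprop-1-ene | BrC/C(C)=C\I | intermediate
17 | 1,3-dithiane | C1CSCSC1 | starting material
18 | 2-lithio-1,3-dithiane | [Li]C1SCCCS1 | intermediate (not isolated)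
19 | 2-(triethylsilyl)-1,3-dithiane | CC[Si](CC)(CC)C1SCCCS1 | intermediate
20 | 2-lithio-2-(triethylsilyl)-1,3-dithiane | CC[Si](CC)(CC)C1([Li])SCCCS1 | intermediate (not isolated)
21 | lithium C7 alkoxide of the ring-opened adduct (C9 still C-silylated; O3–SiEt3; C9 trans to O7) | CC[Si](CC)(CC)OC[C@@]1(C)CC[C@](O[Li])(C(C)C)[C@@H]1C1(SCCCS1)[Si](CC)(CC)CC | intermediate (not isolated)
22 | C9-lithiated dithiane after the 1,4-Brook shift (O7–SiEt3; O3–SiEt3) | CC[Si](CC)(CC)OC[C@@]1(C)CC[C@](O[Si](CC)(CC)CC)(C(C)C)[C@@H]1C1([Li])SCCCS1 | intermediate (not isolated)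
23 | 2-[(1R,2S,5S)-2-isopropyl-5-methyl-2-(triethylsilyloxy)-5-(triethylsilyloxymethyl)cyclopentyl]-2-[(Z)-3-iodo-2-methylprop-2-en-1-yl]-1,3-dithiane | CC[Si](CC)(CC)OC[C@@]1(C)CC[C@](O[Si](CC)(CC)CC)(C(C)C)[C@@H]1C1(SCCCS1)C/C(C)=C\I | intermediate
24 | [(1S,2R,3S)-2-{2-[(Z)-3-iodo-2-methylprop-2-en-1-yl]-1,3-dithian-2-yl}-3-isopropyl-1-methyl-3-(triethylsilyloxy)cyclopentyl]methanol | OC[C@@]1(C)CC[C@](O[Si](CC)(CC)CC)(C(C)C)[C@@H]1C1(SCCCS1)C/C(C)=C\I | intermediate
25 | (1S,2R,3S)-2-{2-[(Z)-3-iodo-2-methylprop-2-en-1-yl]-1,3-dithian-2-yl}-3-isopropyl-1-methyl-3-(triethylsilyloxy)cyclopentane-1-carbaldehyde | O=C[C@@]1(C)CC[C@](O[Si](CC)(CC)CC)(C(C)C)[C@@H]1C1(SCCCS1)C/C(C)=C\I | intermediate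
26 | (Z)-alkenylchromium dichloride from 25 (C2–CrCl2 in place of C2–I) | O=C[C@@]1(C)CC[C@](O[Si](CC)(CC)CC)(C(C)C)[C@@H]1C1(SCCCS1)C/C(C)=C\[Cr](Cl)Cl | intermediate (not isolated)
27 | (3R,4S,7S,8R)-hydroazulene allylic alcohol: C1=C2, C3–OH trans to the C4 methyl, C7–OSiEt3 cis to H8, C9 as 1,3-dithiane, trans ring fusion | CC1=C[C@@H](O)[C@@]2(C)CC[C@](O[Si](CC)(CC)CC)(C(C)C)[C@@H]2C2(SCCCS2)C1 | intermediate
28 | (3R,4S,7S,8R)-C3 3-methylbutanoate of 27 | CC1=C[C@@H](OC(=O)CC(C)C)[C@@]2(C)CC[C@](O[Si](CC)(CC)CC)(C(C)C)[C@@H]2C2(SCCCS2)C1 | intermediate
29 | (3R,4S,7S,8R)-C9 ketone: C3 3-methylbutanoate, C7–OSiEt3 | CC1=C[C@@H](OC(=O)CC(C)C)[C@@]2(C)CC[C@](O[Si](CC)(CC)CC)(C(C)C)[C@@H]2C(=O)C1 | intermediate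
30 | (3R,4S,7S,8S,9R)-C9 alcohol: O9 cis to the C4 methyl, C3 3-methylbutanoate, C7–OSiEt3 | CC1=C[C@@H](OC(=O)CC(C)C)[C@@]2(C)CC[C@](O[Si](CC)(CC)CC)(C(C)C)[C@@H]2[C@H](O)C1 | intermediate
31 | 4-hydroxybenzoic acid | OC(=O)c1ccc(O)cc1 | starting material
32 | tert-butyldimethylsilyl 4-(tert-butyldimethylsilyloxy)benzoate | CC(C)(C)[Si](C)(C)OC(=O)c1ccc(O[Si](C)(C)C(C)(C)C)cc1 | intermediate (not isolated)
33 | 4-(tert-butyldimethylsilyloxy)benzoic acid | CC(C)(C)[Si](C)(C)Oc1ccc(C(=O)O)cc1 | intermediate
34 | 4-(tert-butyldimethylsilyloxy)benzoic 2,4,6-trichlorobenzoic anhydride | CC(C)(C)[Si](C)(C)Oc1ccc(C(=O)OC(=O)c2c(Cl)cc(Cl)cc2Cl)cc1 | intermediate (not isolated)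
35 | (3R,4S,7S,8S,9R)-bis-silyl ether of the target: O7–SiEt3, aryl O–Si-t-BuMe2 | CC1=C[C@@H](OC(=O)CC(C)C)[C@@]2(C)CC[C@](O[Si](CC)(CC)CC)(C(C)C)[C@@H]2[C@H](OC(=O)c2ccc(O[Si](C)(C)C(C)(C)C)cc2)C1 | intermediate
36 | (3S,3aS,4R,8R,8aS)-3-hydroxy-3-isopropyl-6,8a-dimethyl-8-(3-methylbutanoyloxy)-1,2,3,3a,4,5,8,8a-octahydroazulen-4-yl 4-hydroxybenzoate | CC1=C[C@@H](OC(=O)CC(C)C)[C@@]2(C)CC[C@](O)(C(C)C)[C@@H]2[C@H](OC(=O)c2ccc(O)cc2)C1 | target

## Step count and least certain steps

Total step count: 20. Longest linear sequence: 15 steps (steps 1, 3–7, 11–17, 19, 20, from 1 to 36). Side branches are step 2, steps 8–9, step 10 and step 18.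

**Step 14 (key step).**
- *What may go wrong.* Poor facial selectivity at C3 is the most likely problem. The two chair-like closures differ only in whether the chromium-bound oxygen or the hydrogen lies anti to the C4 methyl. Slowing of the nickel cycle by thioketal sulfur is a lesser concern.
- *Fallback.* It sets out from 25. If the closure delivers mainly the C3-epimeric allylic alcohol F1, oxidation and re-reduction would not help, because hydride would be expected to come again from the face away from the methyl and return the same epimer. F1 is instead esterified with inversion under Mitsunobu conditions (PPh3, diisopropyl azodicarboxylate, 3-methylbutanoic acid, toluene). The carboxylate enters from the face opposite the angular methyl, and the route is rejoined at 28.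

**Step 11.**
- *What may go wrong.* Steric retardation of the SN2 opening at C8: a tertiary carbanion must attack a carbon flanked by a quaternary and a fully substituted centre, so base-induced isomerisation of the epoxide to an allylic alcohol, or no reaction, may win.
- *Fallback.* It sets out from 12 and separates the three events. The smaller 2-lithio-1,3-dithiane 18, used in excess in THF/DMPU, opens the epoxide to the tertiary hydroxy dithiane F2. Et3SiOTf with 2,6-lutidine gives the bis-silyl ether F3. Metalation of C9 with t-BuLi in THF/HMPA at –78 °C gives 22, and alkylation with 16 returns to the route at 23.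

**Step 17.**
- *What may go wrong.* Erosion of facial selectivity if the C7 silyloxy group screens the face that the angular methyl leaves open, giving the C9 epimer.
- *Fallback.* It sets out from 29 and replaces steric control by hydroxyl direction.
  - HF·pyridine removes the O7 silyl group to give the β-hydroxy ketone F4.
  - Me4NBH(OAc)3 in MeCN/AcOH at –20 °C binds O7 and delivers hydride within the molecule to the O7 face of C9, giving the diol F5.
  - Yamaguchi acylation with 34 takes the secondary C9 hydroxyl in preference to the tertiary one, giving the aryl silyl ether F6.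
  - HF·pyridine frees the phenol, and the route is rejoined at 36.
  - This variant also avoids the late cleavage of a hindered tertiary silyl ether.

**Step 4.**
- *What may go wrong.* Enolisation of the α-branched ketone by the lithiated diazo reagent in competition with addition, so that 7 is returned.
- *Fallback.* It sets out from 7. Wittig chloromethylenation (ylide from (chloromethyl)triphenylphosphonium chloride and KN(SiMe3)2, THF) gives the chloroalkene F7. KN(SiMe3)2 in Et2O then effects α-elimination to the same carbene 8, which inserts as before, and the route is rejoined at 9.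

## Further compounds

F1 | step 14 | (3S,4S,7S,8R)-C3 epimer of 27 (C3–OH cis to the C4 methyl) | CC1=C[C@H](O)[C@@]2(C)CC[C@](O[Si](CC)(CC)CC)(C(C)C)[C@@H]2C2(SCCCS2)C1
F2 | step 11 | (1S,2R,3S)-2-(1,3-dithian-2-yl)-1-isopropyl-3-methyl-3-[(triethylsilyloxy)methyl]cyclopentan-1-ol | CC[Si](CC)(CC)OC[C@@]1(C)CC[C@](O)(C(C)C)[C@@H]1C1SCCCS1
F3 | step 11 | O7-triethylsilyl ether of F2 | CC[Si](CC)(CC)OC[C@@]1(C)CC[C@](O[Si](CC)(CC)CC)(C(C)C)[C@@H]1C1SCCCS1
F4 | step 17 | (3R,4S,7S,8R)-C7 hydroxy C9 ketone (29 without the silyl group) | CC1=C[C@@H](OC(=O)CC(C)C)[C@@]2(C)CC[C@](O)(C(C)C)[C@@H]2C(=O)C1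
F5 | step 17 | (3R,4S,7S,8S,9R)-C7,C9 diol C3 3-methylbutanoate | CC1=C[C@@H](OC(=O)CC(C)C)[C@@]2(C)CC[C@](O)(C(C)C)[C@@H]2[C@H](O)C1
F6 | step 17 | (3R,4S,7S,8S,9R)-target with the phenol as tert-butyldimethylsilyl ether and O7 free | CC1=C[C@@H](OC(=O)CC(C)C)[C@@]2(C)CC[C@](O)(C(C)C)[C@@H]2[C@H](OC(=O)c2ccc(O[Si](C)(C)C(C)(C)C)cc2)C1
F7 | step 4 | tert-butyl{[(2S)-5-(chloromethylidene)-2,6-dimethylheptyl]oxy}diphenylsilane (alkene isomers) | CC(C)C(=CCl)CC[C@H](C)CO[Si](c1ccccc1)(c1ccccc1)C(C)(C)C
A1 | alternative 1 | methyl (1R,2S)-2-[(tert-butyldiphenylsilyloxy)methyl]-2-methyl-5-oxocyclopentane-1-carboxylate | COC(=O)[C@H]1C(=O)CC[C@]1(C)CO[Si](c1ccccc1)(c1ccccc1)C(C)(C)C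
A2 | alternative 1 | methyl (S)-7-[(tert-butyldiphenylsilyl)oxy]-2-diazo-6-methyl-3-oxoheptanoate | COC(=O)C(=[N+]=[N-])C(=O)CC[C@H](C)CO[Si](c1ccccc1)(c1ccccc1)C(C)(C)C
A3 | alternative 2 | bridged iodolactone: 6-iodo-1-isopropyl-4-methyl-7-{2-[(Z)-3-bromo-2-methylprop-2-en-1-yl]-1,3-dioxolan-2-yl}-2-oxabicyclo[2.2.1]heptan-3-one, iodine trans to the lactone oxygen | O=C1O[C@]2(C(C)C)[C@@H](I)C[C@@]1(C)[C@H]2C1(OCCO1)C/C(C)=C\Br
A4 | alternative 2 | (1S,2S)-2-{2-[(Z)-3-bromo-2-methylprop-2-en-1-yl]-1,3-dioxolan-2-yl}-3-isopropyl-1-methylcyclopent-3-ene-1-carboxylic acid | OC(=O)[C@@]1(C)CC=C(C(C)C)[C@@H]1C1(OCCO1)C/C(C)=C\Br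
A5 | alternative 3 | bicyclic cycloheptadiene methyl ester with tert-butyldimethylsilyloxy groups on C3 and C9 (C1=C2 and C8=C9) | COC(=O)C1=C[C@@H](O[Si](C)(C)C(C)(C)C)[C@@]2(C)CCCC2=C(O[Si](C)(C)C(C)(C)C)C1
A6 | alternative 3 | methyl (E)-4-(tert-butyldimethylsilyloxy)-2-diazobut-3-enoate | COC(=O)C(=[N+]=[N-])/C=C/O[Si](C)(C)C(C)(C)C
A7 | alternative 3 | tert-butyldimethyl{[1-(2-methylcyclopent-1-en-1-yl)ethenyl]oxy}silane | C=C(O[Si](C)(C)C(C)(C)C)C1=C(C)CCC1
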